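**Plan**

- Cuts, in retrosynthetic order: the C15 acetate is removed last; C13=C14, C15 and the C13 methyl come from a terminal alkyne; the C7–O bond comes from 1,3-transposition of a C9 carbinol, so C9–C11 is cut back to a C9 ketone; C6–O comes from a C6 ketone; ring A is cut at C1–C2 and C3–C4.
- Enabling feature: ring A hangs on the vicinal ring B atoms C5 and C10 through C4 (gem-dimethyl, so a tertiary radical from an isopropenyl group) and C1 (a CH2 on quaternary C10, so an aldehyde). A two-carbon C2–C3 acceptor can bridge them.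
- What is left of ring B (C5 isopropenyl, C7=C8 with the C8 methyl, C9 carbonyl, C10 open to two alkylations) is (R)-carvone.
- Forward: the carvone ring becomes ring B and C10 is made quaternary; ring A is annulated by radical addition to a vinylphosphonium salt followed by intramolecular Wittig closure; ring B is then oxidised at C6, the chain is added at C9, oxygen is moved to C7 and the chain is completed.
- Stereochemistry: C5 from (R)-carvone; C10 by aldol anti to the isopropenyl group; C6 by α-face hydride delivery; C7 by addition anti to the 6β C–O bond; 13E by syn-carboalumination.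

Key step: step 4

Remark: locants C1–C17 are labdane numbers (ring A: C1–C5, C10; ring B: C5–C10; chain C11–C16; C17 on C8). The C9 carbinol configuration of 12 and 13 is drawn for the expected α-face addition and is lost in step 9.

**Route**

Step 1
Reactants: 1 (R)-(−)-carvone
Product: 2 (5R)-2,6-dimethyl-5-(prop-1-en-2-yl)cyclohex-2-en-1-one (both C6 epimers)
Conditions: LiN(i-Pr)2, THF, −78 °C; MeI, −78 → 0 °C
Reagents that add atoms: iodomethane, CI
Why: Kinetic α′-deprotonation of the enone and C-methylation of the lithium enolate (enolate alkylation) should give 2 as an epimer mixture, which does not matter because this center is enolised again in step 2.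

Step 2
Reactants: 2 (5R)-2,6-dimethyl-5-(prop-1-en-2-yl)cyclohex-2-en-1-one
Product: 3 (5S,6R)-6-(hydroxymethyl)-2,6-dimethyl-5-(prop-1-en-2-yl)cyclohex-2-en-1-one
Conditions: LiN(i-Pr)2, THF, −78 °C; CH2O (gas, from cracked paraformaldehyde), −78 °C; H2O work-up
Reagents that add atoms: formaldehyde, C=O
Why: The regenerated α′-enolate should undergo crossed aldol addition to formaldehyde on the face anti to the neighbouring isopropenyl group (substrate control, as in second α′-alkylations of carvone), which sets the quaternary center with hydroxymethyl trans and methyl cis to isopropenyl.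

Step 3
Reactants: 3 (5S,6R)-6-(hydroxymethyl)-2,6-dimethyl-5-(prop-1-en-2-yl)cyclohex-2-en-1-one
Product: 4 (1R,6S)-1,3-dimethyl-2-oxo-6-(prop-1-en-2-yl)cyclohex-3-ene-1-carbaldehyde
Conditions: Dess–Martin periodinane, CH2Cl2, 0 °C → rt
Reagents that add atoms: none
Why: Dess–Martin oxidation of the neopentyl primary alcohol should stop at the aldehyde under neutral conditions that spare the non-enolisable β-keto aldehyde from retro-Claisen cleavage.

Step 4
Reactants: 4 (1R,6S)-1,3-dimethyl-2-oxo-6-(prop-1-en-2-yl)cyclohex-3-ene-1-carbaldehyde; 5 triphenyl(vinyl)phosphonium bromide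
Product: 7 (4aS,8aS)-2,5,5,8a-tetramethyl-4a,5,6,8a-tetrahydronaphthalen-1(4H)-one, via phosphonium bromide 6 (not isolated)
Conditions: Fe(acac)3 (30 mol %), PhSiH3, i-PrOH/THF, 40 °C; then KOt-Bu, 0 °C → rt, same flask
Reagents that add atoms: none
Why: Proposed new method: an iron hydride formed from Fe(acac)3 and PhSiH3 should transfer a hydrogen atom to the CH2 terminus of the isopropenyl group (Markovnikov MHAT), the tertiary C4 radical should add to the unsubstituted carbon of the electron-poor vinylphosphonium 5 (C3–C4 bond, Giese addition), and reduction of the α-phosphonio radical by divalent iron with protonation by i-PrOH gives salt 6, whose ylide (KOt-Bu) closes ring A by intramolecular Wittig olefination of the C1 formyl group (C1=C2 bond, loss of Ph3PO). The closest known reaction types are the iron-hydride reductive coupling of 1,1-disubstituted alkenes with electron-poor alkenes, its radical–polar crossover annulation variant in which a γ,δ-unsaturated aldehyde and an enone or enal are joined by Giese addition and aldol closure, and the annulation in which a nucleophile adds to a vinylphosphonium salt and the resulting ylide undergoes intramolecular Wittig reaction; here the carbon radical takes the role of that nucleophile. Ring A closes as a six-membered ring in a (4+2) sense, the second bond by attack of the ylide carbon on the aldehyde (6-exo-trig, through the oxaphosphetane). No new stereocenter arises (C4 carries two methyls, C1 and C2 become sp2); the trans ring fusion is already fixed by C5 and C10 of 4, where isopropenyl and formyl are trans-diequatorial and can be bridged without strain. The step needs hydrogen-atom transfer to the electron-rich 1,1-disubstituted alkene and not to the enone (iron hydrides react far faster with unactivated alkenes), intermolecular capture by 5 and not by the internal enone (which would need a four-membered or bridged ring), and olefination of the aldehyde and not of the C9 ketone (which would give an anti-Bredt bridgehead alkene).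

Step 5
Reactants: 7 (4aS,8aS)-2,5,5,8a-tetramethyl-4a,5,6,8a-tetrahydronaphthalen-1(4H)-one
Product: 8 (4aS,8aS)-2,5,5,8a-tetramethyl-4a,5,6,7,8,8a-hexahydronaphthalen-1(4H)-one
Conditions: H2 (1 atm), RhCl(PPh3)3 (5 mol %), benzene/EtOH, rt
Reagents that add atoms: none
Why: Homogeneous hydrogenation with RhCl(PPh3)3 should saturate the cis-disubstituted ring A alkene and leave the trisubstituted conjugated enone untouched, as in the selective reduction of the isopropenyl group of carvone.

Step 6
Reactants: 8 (4aS,8aS)-2,5,5,8a-tetramethyl-4a,5,6,7,8,8a-hexahydronaphthalen-1(4H)-one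
Product: 9 (4aS,8aS)-2,5,5,8a-tetramethyl-4a,5,6,7,8,8a-hexahydronaphthalene-1,4-dione
Conditions: Pd(OH)2/C (5 mol %), t-BuOOH, K2CO3 (cat.), CH2Cl2, rt
Reagents that add atoms: tert-butyl hydroperoxide, CC(C)(C)OO
Why: Palladium/tert-butyl hydroperoxide γ-oxidation of the enone (allylic oxidation through the tert-butylperoxy radical and the stabilised C6 radical) should convert the only γ-methylene into the ene-1,4-dione, as in the oxidation of steroidal 4-en-3-ones to 4-ene-3,6-diones.

Step 7
Reactants: 9 (4aS,8aS)-2,5,5,8a-tetramethyl-4a,5,6,7,8,8a-hexahydronaphthalene-1,4-dione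
Product: 10 (4R,4aS,8aS)-4-hydroxy-2,5,5,8a-tetramethyl-4a,5,6,7,8,8a-hexahydronaphthalen-1(4H)-one
Conditions: NaBH4, CeCl3·7H2O, MeOH, −78 °C
Reagents that add atoms: none
Why: Luche reduction should attack the less hindered C6 carbonyl (C9 is flanked by quaternary C10 and methyl-bearing C8, compare the selective C4 reduction of 2,6,6-trimethylcyclohex-2-ene-1,4-dione) from the α face opposite the syn-axial C10 and C4 methyls, which gives the axial 6β-alcohol.

Step 8
Reactants: 10 (4R,4aS,8aS)-4-hydroxy-2,5,5,8a-tetramethyl-4a,5,6,7,8,8a-hexahydronaphthalen-1(4H)-one; 11 (4-bromobut-1-yn-1-yl)trimethylsilane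
Product: 13 (1S,4R,4aS,8aS)-1-(but-3-yn-1-yl)-2,5,5,8a-tetramethyl-1,4,4a,5,6,7,8,8a-octahydronaphthalene-1,4-diol, via silylalkyne diol 12 (not isolated)
Conditions: 11, Mg, THF (Grignard reagent, 3 equiv); LaCl3·2LiCl (30 mol %), 10, THF, 0 °C → rt; then MeOH, K2CO3 (cat.), rt
Reagents that add atoms: none
Why: Lanthanum-promoted Grignard 1,2-addition to the hindered enone carbonyl (the first equivalent deprotonates the hydroxyl), followed in the same flask by base-mediated methanolysis of the alkynyl C–Si bond, should give 13; attack is expected anti to the axial C10 methyl, and either C9 epimer serves.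

Step 9
Reactants: 13 (1S,4R,4aS,8aS)-1-(but-3-yn-1-yl)-2,5,5,8a-tetramethyl-1,4,4a,5,6,7,8,8a-octahydronaphthalene-1,4-diol
Product: 14 (1S,2S,4aS,8aS)-4-(but-3-yn-1-yl)-3,4a,8,8-tetramethyl-1,2,4a,5,6,7,8,8a-octahydronaphthalene-1,2-diol
Conditions: HClO4 (5 mol %), THF/H2O (4:1), 0 °C → rt
Reagents that add atoms: water, O
Why: Acid-catalysed 1,3-allylic transposition (SN1′ hydration) ionises the tertiary allylic alcohol, and water should add to the C7 terminus of the allyl cation anti to the pseudoaxial 6β C–O bond (α face), giving the more stable tetrasubstituted C8=C9 alkene and the trans-diaxial 6β,7α-diol.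

Step 10
Reactants: 14 (1S,2S,4aS,8aS)-4-(but-3-yn-1-yl)-3,4a,8,8-tetramethyl-1,2,4a,5,6,7,8,8a-octahydronaphthalene-1,2-diol
Product: 16 (1S,2S,4aS,8aS)-4-[(3E)-5-hydroxy-3-methylpent-3-en-1-yl]-3,4a,8,8-tetramethyl-1,2,4a,5,6,7,8,8a-octahydronaphthalene-1,2-diol, via alkenylalane 15 (not isolated)
Conditions: Me3Al (5 equiv), Cp2ZrCl2 (25 mol %), CH2Cl2, 0 °C → rt; then (CH2O)n, THF, rt; H2O work-up
Reagents that add atoms: trimethylaluminium, C[Al](C)C; formaldehyde (from paraformaldehyde), C=O
Why: Zirconocene-catalysed syn-methylalumination of the terminal alkyne (carboalumination) places methyl on C13 and aluminium on C14, and alkenylalane 15 should add to formaldehyde with retention, which fixes the 13E geometry; the tetrasubstituted ring alkene is inert and the two hydroxyls travel as aluminium alkoxides.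

Step 11
Reactants: 16 (1S,2S,4aS,8aS)-4-[(3E)-5-hydroxy-3-methylpent-3-en-1-yl]-3,4a,8,8-tetramethyl-1,2,4a,5,6,7,8,8a-octahydronaphthalene-1,2-diol
Product: 17 (1S,2S,4aS,8aS)-4-[(3E)-5-acetoxy-3-methylpent-3-en-1-yl]-3,4a,8,8-tetramethyl-1,2,4a,5,6,7,8,8a-octahydronaphthalene-1,2-diyl diacetate
Conditions: Ac2O, DMAP (cat.), pyridine, rt → 40 °C
Reagents that add atoms: acetic anhydride, CC(=O)OC(C)=O
Why: DMAP-catalysed acylation with excess acetic anhydride should esterify the primary and both secondary hydroxyls, including the hindered axial 6β-OH.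

Step 12
Reactants: 17 (1S,2S,4aS,8aS)-4-[(3E)-5-acetoxy-3-methylpent-3-en-1-yl]-3,4a,8,8-tetramethyl-1,2,4a,5,6,7,8,8a-octahydronaphthalene-1,2-diyl diacetate
Product: 18 (1S,2S,4aS,8aS)-4-[(3E)-5-hydroxy-3-methylpent-3-en-1-yl]-3,4a,8,8-tetramethyl-1,2,4a,5,6,7,8,8a-octahydronaphthalene-1,2-diyl diacetate (CNP0187815.1)
Conditions: Candida antarctica lipase B (immobilised), phosphate buffer pH 7/acetone (9:1), 30 °C
Reagents that add atoms: none
Why: Lipase-catalysed regioselective ester hydrolysis should cleave only the unhindered primary allylic acetate, because the two secondary acetates on the congested decalin do not fit the active site, and neutral pH prevents acyl migration.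

**Compound list**

1 | (R)-(−)-carvone | C=C(C)[C@@H]1CC=C(C)C(=O)C1 | starting material
2 | (5R)-2,6-dimethyl-5-(prop-1-en-2-yl)cyclohex-2-en-1-one (6-methylcarvone, C6 epimers) | C1C=C(C)C(=O)C(C)[C@@H]1C(C)=C | intermediate
3 | (5S,6R)-6-(hydroxymethyl)-2,6-dimethyl-5-(prop-1-en-2-yl)cyclohex-2-en-1-one | C1C=C(C)C(=O)[C@@](C)(CO)[C@@H]1C(C)=C | intermediate
4 | (1R,6S)-1,3-dimethyl-2-oxo-6-(prop-1-en-2-yl)cyclohex-3-ene-1-carbaldehyde | C1C=C(C)C(=O)[C@@](C)(C=O)[C@@H]1C(C)=C | intermediate
5 | triphenyl(vinyl)phosphonium bromide | C=C[P+](c1ccccc1)(c1ccccc1)c1ccccc1.[Br-] | starting material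
6 | {3-[(1S,2R)-2-formyl-2,4-dimethyl-3-oxocyclohex-4-en-1-yl]-3-methylbutyl}triphenylphosphonium bromide (not isolated) | C1C=C(C)C(=O)[C@@](C)(C=O)[C@@H]1C(C)(C)CC[P+](c1ccccc1)(c1ccccc1)c1ccccc1.[Br-] | intermediate
7 | (4aS,8aS)-2,5,5,8a-tetramethyl-4a,5,6,8a-tetrahydronaphthalen-1(4H)-one | C1C=C(C)C(=O)[C@@]2(C)C=CCC(C)(C)[C@H]12 | intermediate
8 | (4aS,8aS)-2,5,5,8a-tetramethyl-4a,5,6,7,8,8a-hexahydronaphthalen-1(4H)-one | C1C=C(C)C(=O)[C@@]2(C)CCCC(C)(C)[C@H]12 | intermediate
9 | (4aS,8aS)-2,5,5,8a-tetramethyl-4a,5,6,7,8,8a-hexahydronaphthalene-1,4-dione | O=C1C=C(C)C(=O)[C@@]2(C)CCCC(C)(C)[C@H]12 | intermediate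
10 | (4R,4aS,8aS)-4-hydroxy-2,5,5,8a-tetramethyl-4a,5,6,7,8,8a-hexahydronaphthalen-1(4H)-one (6β-hydroxy enone) | O[C@@H]1C=C(C)C(=O)[C@@]2(C)CCCC(C)(C)[C@H]12 | intermediate
11 | (4-bromobut-1-yn-1-yl)trimethylsilane | C[Si](C)(C)C#CCCBr | starting material
12 | (1S,4R,4aS,8aS)-2,5,5,8a-tetramethyl-1-[4-(trimethylsilyl)but-3-yn-1-yl]-1,4,4a,5,6,7,8,8a-octahydronaphthalene-1,4-diol (not isolated) | O[C@@H]1C=C(C)[C@@](O)(CCC#C[Si](C)(C)C)[C@@]2(C)CCCC(C)(C)[C@H]12 | intermediate
13 | (1S,4R,4aS,8aS)-1-(but-3-yn-1-yl)-2,5,5,8a-tetramethyl-1,4,4a,5,6,7,8,8a-octahydronaphthalene-1,4-diol | O[C@@H]1C=C(C)[C@@](O)(CCC#C)[C@@]2(C)CCCC(C)(C)[C@H]12 | intermediate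
14 | (1S,2S,4aS,8aS)-4-(but-3-yn-1-yl)-3,4a,8,8-tetramethyl-1,2,4a,5,6,7,8,8a-octahydronaphthalene-1,2-diol (6β,7α-diol) | O[C@@H]1[C@@H](O)C(C)=C(CCC#C)[C@@]2(C)CCCC(C)(C)[C@H]12 | intermediate
15 | (E)-alkenyldimethylalane from 14, methyl on C13 and AlMe2 on C14, both hydroxyls as OAlMe2 (not isolated) | C[Al](C)O[C@@H]1[C@@H](O[Al](C)C)C(C)=C(CC/C(C)=C/[Al](C)C)[C@@]2(C)CCCC(C)(C)[C@H]12 | intermediate
16 | (1S,2S,4aS,8aS)-4-[(3E)-5-hydroxy-3-methylpent-3-en-1-yl]-3,4a,8,8-tetramethyl-1,2,4a,5,6,7,8,8a-octahydronaphthalene-1,2-diol | O[C@@H]1[C@@H](O)C(C)=C(CC/C(C)=C/CO)[C@@]2(C)CCCC(C)(C)[C@H]12 | intermediate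
17 | (1S,2S,4aS,8aS)-4-[(3E)-5-acetoxy-3-methylpent-3-en-1-yl]-3,4a,8,8-tetramethyl-1,2,4a,5,6,7,8,8a-octahydronaphthalene-1,2-diyl diacetate | CC(=O)O[C@@H]1[C@@H](OC(C)=O)C(C)=C(CC/C(C)=C/COC(C)=O)[C@@]2(C)CCCC(C)(C)[C@H]12 | intermediate
18 | (1S,2S,4aS,8aS)-4-[(3E)-5-hydroxy-3-methylpent-3-en-1-yl]-3,4a,8,8-tetramethyl-1,2,4a,5,6,7,8,8a-octahydronaphthalene-1,2-diyl diacetate (6β,7α-diacetoxylabda-8,13E-dien-15-ol) | CC(=O)O[C@@H]1[C@@H](OC(C)=O)C(C)=C(CC/C(C)=C/CO)[C@@]2(C)CCCC(C)(C)[C@H]12 | target

Total step count: 12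
Longest linear sequence: 12 steps, from 1 to 18

**Steps most likely to fail**

Step 4 (Proposed new method). The α-phosphonio radical may be quenched without clean formation of 6, or residual silane activated by the alkoxide base may reduce the formyl group before the ylide closes the ring, so that only one of the two bonds forms. Fallback with known chemistry, from 4: the iron-hydride radical–polar crossover annulation with acrolein (Fe(acac)3 cat., PhSiH3, ethylene glycol, 1,2-dichloroethane, 0 °C; MHAT, Giese addition, then aldol closure of the enolate onto the formyl group) should give the ring A β-hydroxy aldehyde F1. Acid-catalysed dehydration (TsOH, toluene, 80 °C) gives the ring A enal F2. Tsuji–Wilkinson decarbonylation with stoichiometric RhCl(PPh3)3 (toluene, 110 °C) removes the formyl group and comes back to the route at 7.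

Step 9. Water capture at C7 may show poor facial selectivity, and proton loss from the allyl cation to dienes may compete. Fallback from 13: acetylation of the secondary hydroxyl only (Ac2O, pyridine) gives the 6β-monoacetate F3. Babler–Dauben oxidative transposition with [C5H5NH][CrO3Cl] in CH2Cl2 moves the oxygen from C9 to C7 and gives the 6β-acetoxy-8-en-7-one F4. Luche reduction, with hydride entering anti to the axial acetoxy group, gives the 7β-alcohol F5. Mitsunobu inversion (4-nitrobenzoic acid, PPh3, DIAD) gives the 7α-(4-nitrobenzoate) F6. Methanolysis of both esters (K2CO3, MeOH) comes back to the route at 14.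

Step 7. Discrimination between the two carbonyls may be poor, or conjugate reduction of the ene-dione may compete. Fallback from 8, which changes the order so that only one carbonyl is ever present: the Grignard reagent of 11 (LaCl3·2LiCl, THF) is added to the single carbonyl of 8 to give the tertiary allylic alcohol F7. Chromium-free radical allylic oxidation at C6 (Rh2(cap)4, dirhodium tetracaprolactamate, t-BuOOH), which does not transpose the tertiary allylic alcohol, gives the γ-hydroxy enone F8. Luche reduction from the α face comes back to the route at 12, which is desilylated to 13 as in step 8.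

**Further compounds**

F1 | step 4 | (4aS,8aR)-1-hydroxy-4,4,7,8a-tetramethyl-8-oxo-1,2,3,4,4a,5,8,8a-octahydronaphthalene-2-carbaldehyde (epimers at C1 and C2) | C1C=C(C)C(=O)[C@@]2(C)C(O)C(C=O)CC(C)(C)[C@H]12
F2 | step 4 | (4aS,8aS)-4,4,7,8a-tetramethyl-8-oxo-3,4,4a,5,8,8a-hexahydronaphthalene-2-carbaldehyde | C1C=C(C)C(=O)[C@@]2(C)C=C(C=O)CC(C)(C)[C@H]12
F3 | step 9 | (1R,4S,4aS,8aS)-4-(but-3-yn-1-yl)-4-hydroxy-3,5,5? see name below | CC(=O)O[C@@H]1C=C(C)[C@@](O)(CCC#C)[C@@]2(C)CCCC(C)(C)[C@H]12
F4 | step 9 | (1S,4aS,8aS)-4-(but-3-yn-1-yl)-3,4a,8,8-tetramethyl-2-oxo-1,2,4a,5,6,7,8,8a-octahydronaphthalen-1-yl acetate | CC(=O)O[C@@H]1C(=O)C(C)=C(CCC#C)[C@@]2(C)CCCC(C)(C)[C@H]12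
F5 | step 9 | (1S,2R,4aS,8aS)-4-(but-3-yn-1-yl)-2-hydroxy-3,4a,8,8-tetramethyl-1,2,4a,5,6,7,8,8a-octahydronaphthalen-1-yl acetate | CC(=O)O[C@@H]1[C@H](O)C(C)=C(CCC#C)[C@@]2(C)CCCC(C)(C)[C@H]12
F6 | step 9 | (1S,2S,4aS,8aS)-1-acetoxy-4-(but-3-yn-1-yl)-3,4a,8,8-tetramethyl-1,2,4a,5,6,7,8,8a-octahydronaphthalen-2-yl 4-nitrobenzoate | CC(=O)O[C@@H]1[C@@H](OC(=O)c3ccc(cc3)[N+](=O)[O-])C(C)=C(CCC#C)[C@@]2(C)CCCC(C)(C)[C@H]12
F7 | step 7 | (1S,4aS,8aS)-2,5,5,8a-tetramethyl-1-[4-(trimethylsilyl)but-3-yn-1-yl]-1,4,4a,5,6,7,8,8a-octahydronaphthalen-1-ol | C1C=C(C)[C@@](O)(CCC#C[Si](C)(C)C)[C@@]2(C)CCCC(C)(C)[C@H]12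
F8 | step 7 | (4S,4aS,8aS)-4-hydroxy-3,4a,8,8-tetramethyl-4-[4-(trimethylsilyl)but-3-yn-1-yl]-4a,5,6,7,8,8a-hexahydronaphthalen-1(4H)-one | O=C1C=C(C)[C@@](O)(CCC#C[Si](C)(C)C)[C@@]2(C)CCCC(C)(C)[C@H]12

Name of F3 in full: 6β-monoacetate of 13, (1R,4S,4aS,8aS)-numbering aside, it is 13 with the secondary hydroxyl acetylated and the tertiary C9 hydroxyl free, as its SMILES shows.
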